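## Retrosynthetic overview

1. The last C–C bond is the interflavanyl bond C4 (ring C)–C6 (ring D). It joins a 2,3-cis flavan-4-yl thioether (electrophile) to a 2,3-trans-3,4-trans flavan-3,4-diol (nucleophile), and the benzyl ethers come off at the end.
2. Both halves come from one (2R,3R)-dihydroflavonol. Ketone reduction gives the lower diol. Mesylation, reduction and closure to the 3α,4α-epoxide invert C3, and thiol opening then gives the upper half.
3. Key disconnection: the C3–C4 bond of that dihydroflavonol. A carbene-generated acyl anion (aromatic CHO carbon) attacks an aliphatic CHO carbon, and a dynamic kinetic resolution sets C2 and C3.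
4. The dialdehyde comes from a salicylaldehyde-type phenol and a 2-aryl-3-nitrooxirane, made from 4-(benzyloxy)benzaldehyde and nitromethane followed by epoxidation.
5. Ring order: rings A/D and B/E are bought as arenes. The pyranone ring (later ring C and ring F) is closed once, in the key step, and the two flavan units are joined last.

Assumption: the (5aR,10bS) antipode of the triazolium salt is taken to give the (2R,3R) product. Both antipodes are sold, so the other one is used if the first run shows the opposite sense.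

## Route

Step 1
Reactants: 1 2,3,4-trihydroxybenzaldehyde
Product: 2 3,4-bis(benzyloxy)-2-hydroxybenzaldehyde
Conditions: BnBr (2.1 equiv), K2CO3 (2.2 equiv), DMF, 0 °C to rt
Reagents that add atoms: benzyl bromide, BrCc1ccccc1
Why: Williamson etherification; the 2-OH is hydrogen-bonded to the formyl group and is the least nucleophilic, so two equivalents of BnBr cap only the 4-OH and 3-OH, and no stereocenter is formed.

Step 2
Reactants: 3 4-(benzyloxy)benzaldehyde; 4 nitromethane
Product: 5 (E)-1-(benzyloxy)-4-(2-nitroethenyl)benzene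
Conditions: MeNO2 (5 equiv), NH4OAc (0.5 equiv), AcOH, 100 °C, 3 h
Reagents that add atoms: none
Why: Henry (nitroaldol) condensation with in situ dehydration gives the conjugated (E)-nitroalkene as the thermodynamic product.

Step 3
Reactants: 5 (E)-1-(benzyloxy)-4-(2-nitroethenyl)benzene
Product: 6 racemic trans-2-[4-(benzyloxy)phenyl]-3-nitrooxirane
Conditions: 30% aq. H2O2 (3 equiv), 2 M aq. NaOH (0.5 equiv), MeOH–THF, 0 °C, 30 min; used crude
Reagents that add atoms: hydrogen peroxide, OO
Why: Weitz–Scheffer-type nucleophilic epoxidation; hydroperoxide adds to the β-carbon and the nitronate closes on oxygen to give the trans oxirane as a racemate, which suffices because this center is scrambled and reset in step 4.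

Step 4 (key step)
Reactants: 2 3,4-bis(benzyloxy)-2-hydroxybenzaldehyde; 6 racemic trans-2-[4-(benzyloxy)phenyl]-3-nitrooxirane
Product: 8 (2R,3R)-7,8-bis(benzyloxy)-2-[4-(benzyloxy)phenyl]-3-hydroxychroman-4-one (2,3-trans), via racemic dialdehyde 7 (not isolated)
Conditions: Cs2CO3 (1.3 equiv), 4 Å MS, THF, 0 °C to rt, 2 h (6 limiting, 0.95 equiv); then (5aR,10bS)-2-(pentafluorophenyl)-5a,10b-dihydro-4H,6H-indeno[2,1-b][1,2,4]triazolo[4,3-d][1,4]oxazin-2-ium tetrafluoroborate (10 mol %), rt, 16 h, argon; recrystallise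
Reagents that add atoms: none
Why: Proposed new method: the caesium phenoxide of 2 opens 6 at its benzylic carbon and the α-nitro alkoxide expels nitrite (known behaviour of α-nitro epoxides as 1,2-dielectrophiles) to give 7, whose aromatic formyl carbon the carbene turns into a Breslow-type acyl anion that attacks the aliphatic formyl carbon in a 6-exo crossed benzoin reaction, so two normally electrophilic aldehyde carbons become C4 and C3; the α-aryl-α-aryloxy aldehyde center of 7 racemises quickly through its enolate under carbonate, so the chiral carbene funnels both antipodes into one product (dynamic kinetic resolution) through the transition state that keeps the 2-aryl group pseudo-equatorial and trans to the new carbinol, which sets C2 (R) and C3 (R), trans also being the thermodynamic C3 epimer; the N-pentafluorophenyl carbene adds reversibly and favours benzoin over internal redox chemistry; the closest known reactions are the enantioselective intramolecular aldehyde–ketone benzoin cyclisation to 3-hydroxychroman-4-ones and dynamic kinetic resolutions driven by intramolecular benzoin reactions.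

Step 5
Reactants: 8 (2R,3R)-7,8-bis(benzyloxy)-2-[4-(benzyloxy)phenyl]-3-hydroxychroman-4-one
Product: 9 (2R,3S,4R)-7,8-bis(benzyloxy)-2-[4-(benzyloxy)phenyl]chromane-3,4-diol (2,3-trans-3,4-trans)
Conditions: NaBH4 (1.0 equiv), THF–EtOH (1:1), 0 °C, 1 h
Reagents that add atoms: none
Why: Borohydride ketone reduction; axial hydride attack on the half-chair with 2-aryl and 3-OH equatorial gives the equatorial 4α-alcohol, the established outcome for 2,3-trans-dihydroflavonols, and this sets C4 (R).

Step 6
Reactants: 8 (2R,3R)-7,8-bis(benzyloxy)-2-[4-(benzyloxy)phenyl]-3-hydroxychroman-4-one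
Product: 10 (2R,3R)-7,8-bis(benzyloxy)-2-[4-(benzyloxy)phenyl]-4-oxochroman-3-yl methanesulfonate
Conditions: MsCl (1.3 equiv), pyridine (3 equiv), CH2Cl2, 0 °C to rt
Reagents that add atoms: methanesulfonyl chloride, CS(=O)(=O)Cl
Why: O-sulfonylation of the only free hydroxyl under a weak base gives a trans-3-mesyloxyflavanone, a known stable compound class, with C2 and C3 untouched.

Step 7
Reactants: 10 (2R,3R)-7,8-bis(benzyloxy)-2-[4-(benzyloxy)phenyl]-4-oxochroman-3-yl methanesulfonate
Product: 13 (2R,3S,4S)-4-(benzylsulfanyl)-7,8-bis(benzyloxy)-2-[4-(benzyloxy)phenyl]chroman-3-ol (2α-aryl, 3α-OH, 4β-SBn), via mesyloxy alcohol 11 (not isolated), via alpha-epoxide 12 (not isolated)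
Conditions: NaBH4 (0.6 equiv), THF–EtOH (2:1), −20 °C, 1 h; then BnSH (1.5 equiv), K2CO3 (2.0 equiv), rt to 40 °C, 6 h
Reagents that add atoms: benzyl mercaptan, SCc1ccccc1
Why: Axial hydride delivery gives the 3,4-trans mesyloxy alcohol, its alkoxide displaces the mesylate from the α face (intramolecular Williamson epoxide closure as in trans-3-halochroman-4-ol chemistry, inverting C3), and thiolate opens the benzylic C4 from the free β face (trans-diaxial Fürst–Plattner opening), which gives the 2,3-cis-3,4-trans array.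

Step 8
Reactants: 13 (2R,3S,4S)-4-(benzylsulfanyl)-7,8-bis(benzyloxy)-2-[4-(benzyloxy)phenyl]chroman-3-ol; 9 (2R,3S,4R)-7,8-bis(benzyloxy)-2-[4-(benzyloxy)phenyl]chromane-3,4-diol
Product: 14 hexa-O-benzyl ether of the target (upper unit 2α-aryl, 3α-OH, 4β-aryl; lower unit 2α-aryl, 3β-OH, 4α-OH; C4 of ring C bonded to C6 of ring D)
Conditions: 13 (1 equiv), 9 (4 equiv, excess recovered), AgBF4 (2.5 equiv), THF, 0 °C, 1 h, dark; aq. NaHCO3 quench
Reagents that add atoms: none
Why: Thiophilic activation by monovalent silver ionises only the C4–S bond and leaves the 4-OH of 9 alone, and the 7-OBn-stabilised flavan-4-yl cation is captured in a Friedel–Crafts-type proanthocyanidin coupling by C6 of 9 (ortho to 7-OBn, para to the ring oxygen) from the β face, anti to the 2-aryl and 3-OH groups, which sets the 4β configuration.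

Step 9
Reactants: 14 hexa-O-benzyl ether of the target
Product: 15 epioritin-(4β→6)-oritin-4α-ol, upper unit (2R,3R,4S), lower unit (2R,3S,4R) (target)
Conditions: H2 (1 atm), Pd(OH)2/C (20 wt %), EtOAc–MeOH (1:1), rt, 3 h, stopped at full uptake; work-up under argon
Reagents that add atoms: none
Why: Catalytic hydrogenolysis; aryl benzyl ethers cleave much faster under neutral conditions than a secondary benzylic C–OH or the diarylmethine C–C bond (as in debenzylations that keep a 4-hydroxybenzylic alcohol), so all six stereocenters and the 4-OH survive.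

## Compound list

1 | 2,3,4-trihydroxybenzaldehyde | O=Cc1ccc(O)c(O)c1O | starting material
2 | 3,4-bis(benzyloxy)-2-hydroxybenzaldehyde | O=Cc1ccc(OCc2ccccc2)c(OCc2ccccc2)c1O | intermediate
3 | 4-(benzyloxy)benzaldehyde | O=Cc1ccc(OCc2ccccc2)cc1 | starting material
4 | nitromethane | C[N+](=O)[O-] | starting material
5 | (E)-1-(benzyloxy)-4-(2-nitroethenyl)benzene | [O-][N+](=O)/C=C/c1ccc(OCc2ccccc2)cc1 | intermediate
6 | racemic trans-2-[4-(benzyloxy)phenyl]-3-nitrooxirane (one antipode drawn) | [O-][N+](=O)[C@H]1O[C@@H]1c1ccc(OCc2ccccc2)cc1 | intermediate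
7 | racemic, configurationally labile 3,4-bis(benzyloxy)-2-{1-[4-(benzyloxy)phenyl]-2-oxoethoxy}benzaldehyde | O=CC(Oc1c(C=O)ccc(OCc2ccccc2)c1OCc1ccccc1)c1ccc(OCc2ccccc2)cc1 | intermediate
8 | (2R,3R)-7,8-bis(benzyloxy)-2-[4-(benzyloxy)phenyl]-3-hydroxychroman-4-one | c1cc2c(c(OCc3ccccc3)c1OCc1ccccc1)O[C@H](c1ccc(OCc3ccccc3)cc1)[C@@H](O)C2=O | intermediate
9 | (2R,3S,4R)-7,8-bis(benzyloxy)-2-[4-(benzyloxy)phenyl]chromane-3,4-diol | c1cc2c(c(OCc3ccccc3)c1OCc1ccccc1)O[C@H](c1ccc(OCc3ccccc3)cc1)[C@@H](O)[C@@H]2O | intermediate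
10 | (2R,3R)-7,8-bis(benzyloxy)-2-[4-(benzyloxy)phenyl]-4-oxochroman-3-yl methanesulfonate | c1cc2c(c(OCc3ccccc3)c1OCc1ccccc1)O[C@H](c1ccc(OCc3ccccc3)cc1)[C@@H](OS(C)(=O)=O)C2=O | intermediate
11 | (2R,3S,4R)-7,8-bis(benzyloxy)-2-[4-(benzyloxy)phenyl]-4-hydroxychroman-3-yl methanesulfonate | c1cc2c(c(OCc3ccccc3)c1OCc1ccccc1)O[C@H](c1ccc(OCc3ccccc3)cc1)[C@@H](OS(C)(=O)=O)[C@@H]2O | intermediate
12 | (2R,3R,4R)-7,8-bis(benzyloxy)-2-[4-(benzyloxy)phenyl]-3,4-epoxychromane (oxirane on the α face, cis to the 2-aryl group) | c1cc2c(c(OCc3ccccc3)c1OCc1ccccc1)O[C@H](c1ccc(OCc3ccccc3)cc1)[C@@H]1O[C@@H]12 | intermediate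
13 | (2R,3S,4S)-4-(benzylsulfanyl)-7,8-bis(benzyloxy)-2-[4-(benzyloxy)phenyl]chroman-3-ol | c1cc2c(c(OCc3ccccc3)c1OCc1ccccc1)O[C@H](c1ccc(OCc3ccccc3)cc1)[C@H](O)[C@H]2SCc1ccccc1 | intermediate
14 | hexa-O-benzyl epioritin-(4β→6)-oritin-4α-ol | C(c1ccccc1)Oc1ccc([C@H]2Oc3c(ccc(OCc4ccccc4)c3OCc3ccccc3)[C@H](c3cc4c(c(OCc5ccccc5)c3OCc3ccccc3)O[C@H](c3ccc(OCc5ccccc5)cc3)[C@@H](O)[C@@H]4O)[C@H]2O)cc1 | intermediate
15 | epioritin-(4β→6)-oritin-4α-ol (CNP0391561.5) | Oc1ccc([C@H]2Oc3c(ccc(O)c3O)[C@H](c3cc4c(c(O)c3O)O[C@H](c3ccc(O)cc3)[C@@H](O)[C@@H]4O)[C@H]2O)cc1 | target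

## Step count

- Total step count: 9.
- Longest linear sequence: 7 steps (3 → 5 → 6 → 8 → 10 → 13 → 14 → 15).

## Steps most likely to fail

**Step 4.** Three things can go wrong:
- The carbene may engage the aliphatic aldehyde of 7 and expel the aryloxide (internal redox to an aryl ester).
- The enolate of 7 may add to the aromatic aldehyde (benzofuran pathway).
- Any 2,3-cis adduct that later epimerises at C3 lowers the ee, because the ee of 8 equals the selectivity at C2.

The fallback moves the masked acyl anion from C4 to C3. It sets out from 2 and 5 and comes back at 8. Phenol 2 and nitroalkene 5 are joined by the known organocatalytic oxa-Michael/Henry/dehydration domino reaction, in which the nitronate carbon serves as the acyl anion equivalent. The catalyst is 1-[3,5-bis(trifluoromethyl)phenyl]-3-[(1R,2R)-2-(dimethylamino)cyclohexyl]thiourea or its antipode in toluene, and the product is (R)-7,8-bis(benzyloxy)-2-[4-(benzyloxy)phenyl]-3-nitro-2H-chromene F1. H2O2/NaOH adds anti to the 2-aryl group and gives the 3β,4β-epoxy-3-nitrochromane F2. Dilute aqueous H2SO4 in THF opens it at C4 with loss of nitrous acid to give (2R,4S)-4-hydroxychroman-3-one F3. Me4NBH(OAc)3 delivers hydride from the face of the 4-OH and gives the (2R,3R,4S)-diol F4. DDQ oxidises only the electron-rich benzylic carbinol to the (2R,3S)-2,3-cis-dihydroflavonol F5. NaOAc in EtOH epimerises C3 to the trans ketone 8. The C4 configuration of F3 does not matter, because C4 ends as a ketone.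

**Step 8.** The tri-O-benzylated ring D is only a moderate carbon nucleophile. The free hydroxyls of 9 can give ether-linked dimers, ring A of 13 can compete, and the HBF4 formed can ionise the 4-OH of 9.

The fallback uses a free-phenolic nucleophile, the type of partner known to couple in this flavan class. It sets out from 8 and 13 and comes back at 15. Hydrogenolysis of 8 (H2, Pd(OH)2/C) gives (2R,3R)-3,7,8-trihydroxy-2-(4-hydroxyphenyl)chroman-4-one F6. NaBH4 reduces it to (2R,3S,4R)-2-(4-hydroxyphenyl)chromane-3,4,7,8-tetrol F7. AgBF4 in THF couples 13 to C6 of F7 (5 equiv), which is now ortho to a free 7-OH, to give the dimer benzylated only in its upper unit F8. Hydrogenolysis of its three benzyl ethers gives 15.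

**Step 7.** Three things can go wrong:
- The hydride may give some 3,4-cis alcohol, which cannot close to the epoxide.
- The diaxial conformer needed for closure also aligns the 2-aryl group for a 1,2-shift.
- The electron-rich epoxide may be intercepted by ethanol or hydride.

## Further compounds

F1 | step 4 | (R)-7,8-bis(benzyloxy)-2-[4-(benzyloxy)phenyl]-3-nitro-2H-chromene | c1cc2c(c(OCc3ccccc3)c1OCc1ccccc1)O[C@H](c1ccc(OCc3ccccc3)cc1)C([N+](=O)[O-])=C2
F2 | step 4 | 7,8-bis(benzyloxy)-2α-[4-(benzyloxy)phenyl]-3β,4β-epoxy-3-nitrochromane | c1cc2c(c(OCc3ccccc3)c1OCc1ccccc1)O[C@H](c1ccc(OCc3ccccc3)cc1)[C@@]1([N+](=O)[O-])O[C@H]12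
F3 | step 4 | (2R,4S)-7,8-bis(benzyloxy)-2-[4-(benzyloxy)phenyl]-4-hydroxychroman-3-one | c1cc2c(c(OCc3ccccc3)c1OCc1ccccc1)O[C@H](c1ccc(OCc3ccccc3)cc1)C(=O)[C@H]2O
F4 | step 4 | (2R,3R,4S)-7,8-bis(benzyloxy)-2-[4-(benzyloxy)phenyl]chromane-3,4-diol | c1cc2c(c(OCc3ccccc3)c1OCc1ccccc1)O[C@H](c1ccc(OCc3ccccc3)cc1)[C@H](O)[C@H]2O
F5 | step 4 | (2R,3S)-7,8-bis(benzyloxy)-2-[4-(benzyloxy)phenyl]-3-hydroxychroman-4-one | c1cc2c(c(OCc3ccccc3)c1OCc1ccccc1)O[C@H](c1ccc(OCc3ccccc3)cc1)[C@H](O)C2=O
F6 | step 8 | (2R,3R)-3,7,8-trihydroxy-2-(4-hydroxyphenyl)chroman-4-one | c1cc2c(c(O)c1O)O[C@H](c1ccc(O)cc1)[C@@H](O)C2=O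
F7 | step 8 | (2R,3S,4R)-2-(4-hydroxyphenyl)chromane-3,4,7,8-tetrol | c1cc2c(c(O)c1O)O[C@H](c1ccc(O)cc1)[C@@H](O)[C@@H]2O
F8 | step 8 | epioritin-(4β→6)-oritin-4α-ol benzylated at the three phenols of the upper unit | C(c1ccccc1)Oc1ccc([C@H]2Oc3c(ccc(OCc4ccccc4)c3OCc3ccccc3)[C@H](c3cc4c(c(O)c3O)O[C@H](c3ccc(O)cc3)[C@@H](O)[C@@H]4O)[C@H]2O)cc1
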